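**Retrosynthetic overview**

1. The target is unmasked from an acetal-protected ring enal. The C(CH2OH)=CH bond of the side chain comes from an aldol condensation of a ring CH2CO2t-Bu arm with dienal 29; the arm comes from a cyclopentanone by olefination and hydroxyl-directed hydrogenation.
2. The cyclopentane comes from a spiro-fused cyclobutane: a base-induced α-ketol ring expansion of a 1-hydroxycyclobutane-1-carbaldehyde (lactol 14) inserts the carbinol carbon between the quaternary carbon and the ketone carbon.
3. The cyclobutane comes from a butenolide and ethylene by [2+2] photocycloaddition, which makes the CH2–C(quaternary) and CH2–CH bonds. The butenolide C=C (quaternary carbon to the future side-chain CH) is not in the target and is the bond cleaved in the ring expansion.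
4. Enabling feature: the oxygen of the tertiary alcohol on the cyclohexane carbon next to the spiro carbon and the CH(OH) carbon of the cyclopentane are 1,3-related and cis. This carbinol carbon can therefore be held as the carbonyl of a γ-lactone on that oxygen, which puts the spiro carbon at the β-position of a rigid enone chromophore.
5. Ring order: cyclohexane from (S)-carvone (its isopropenyl group becomes the C(CH3)CHO unit, its ketone carbon the spiro carbon), then the temporary γ-lactone, the temporary cyclobutane, and last the cyclopentane.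

Key step: step 8

**Remarks on the chemistry**

- The oxirane made in step 7 is expected as both epimers at its quaternary carbon. This centre, and the aldehyde α-carbon in 23, is drawn without a descriptor; both epimers converge in step 16.
- The (Z) ring enal (CHO syn to the ring CH that carries the hydroxypropyl chain) is assumed to be the thermodynamically preferred geometry, reached through the oxocarbenium stages of steps 17 and 23.
- The aldol adducts 30 and 31 are mixtures at their two new centres, which disappear in step 21.

**Route**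

Step 1
Reactants: 1 3-iodopropan-1-ol
Product: 2 (3-iodopropoxy)tri(propan-2-yl)silane
Conditions: i-Pr3SiCl, imidazole, CH2Cl2, 0 °C to rt
Reagents that add atoms: chlorotri(propan-2-yl)silane, CC(C)[Si](Cl)(C(C)C)C(C)C
Why: Imidazole-promoted silylation of a primary alcohol gives an ether that should survive the acid of step 4 and all base and hydride steps; no stereocenter is involved.

Step 2
Reactants: 3 (S)-(+)-carvone; 2 (3-iodopropoxy)tri(propan-2-yl)silane
Product: 4 (5S,6R)-2-methyl-5-(prop-1-en-2-yl)-6-[3-(triisopropylsilyloxy)propyl]cyclohex-2-en-1-one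
Conditions: LiN(i-Pr)2, THF, −78 °C; then 2, DMPU, −78 to 0 °C
Reagents that add atoms: none
Why: Kinetic deprotonation at C6 gives the cross-conjugated lithium dienolate, and its alkylation (enolate alkylation) should occur anti to the neighbouring C5 isopropenyl group, setting the new C6 centre trans to it.

Step 3
Reactants: 4 trans-6-alkylcarvone
Product: 5 2,3-epoxy ketone with the oxirane oxygen trans to the isopropenyl group
Conditions: 30% H2O2, NaOH (cat.), MeOH, 0 °C
Reagents that add atoms: hydrogen peroxide, OO
Why: Weitz–Scheffer nucleophilic epoxidation, in which hydroperoxide should add to C3 from the face anti to the isopropenyl group, so that the C2–O bond (the future tertiary alcohol) is set trans to isopropenyl and cis to the C6 chain.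

Step 4
Reactants: 5 epoxy ketone
Product: 6 chlorohydrin (3-chloro-2-hydroxy-2-methyl ketone with Cl trans to OH)
Conditions: LiCl, CF3CO2H, THF, 0 °C to rt
Reagents that add atoms: lithium chloride, [Li+].[Cl-]
Why: Acid-promoted halide opening of the α,β-epoxy ketone, in which chloride should attack the secondary C3 by SN2 (the tertiary carbon next to the carbonyl is deactivated), so the C2–O bond and its configuration are kept.

Step 5
Reactants: 6 chlorohydrin
Product: 7 (2S,5S,6R)-2-hydroxy-2-methyl-5-(prop-1-en-2-yl)-6-[3-(triisopropylsilyloxy)propyl]cyclohexan-1-one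
Conditions: n-Bu3SnH, AIBN (cat.), toluene, 80 °C
Reagents that add atoms: none
Why: Radical-chain dehalogenation with tin hydride removes the chlorine and turns C3 into CH2 without touching the tertiary alcohol, the ketone or the other stereocenters.

Step 6
Reactants: 7 α-hydroxy ketone; 8 (triphenylphosphoranylidene)ketene
Product: 9 (4R,5S,7aS)-7a-methyl-5-(prop-1-en-2-yl)-4-[3-(triisopropylsilyloxy)propyl]-5,6,7,7a-tetrahydro-1-benzofuran-2(4H)-one
Conditions: toluene, 110 °C
Reagents that add atoms: none
Why: Bestmann butenolide synthesis, in which the tertiary hydroxyl adds to the ketene ylide and the resulting acyl-stabilised phosphorane closes onto the neighbouring ketone by intramolecular Wittig reaction; the chain-bearing centre stays in its preferred trans arrangement.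

Step 7
Reactants: 9 bicyclic butenolide
Product: 10 butenolide with the isopropenyl group masked as a 2-methyloxiran-2-yl group (both oxirane epimers)
Conditions: mCPBA, NaHCO3, CH2Cl2, 0 °C
Reagents that add atoms: 3-chloroperbenzoic acid, OOC(=O)c1cccc(Cl)c1
Why: Prilezhaev epoxidation of the electron-rich 1,1-disubstituted alkene (the conjugated butenolide C=C is inert to peracid) removes the only alkene that could interfere with the photocycloaddition and with the hydrogenation of step 13.

Step 8
Reactants: 10 oxirane-masked butenolide; 11 ethylene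
Product: 12 tricyclic cyclobutane lactone (cyclobutane cis-fused to the γ-lactone; lactone cis-fused to the cyclohexane; new CH2 on the quaternary carbon cis to the angular methyl)
Conditions: C2H4 (saturated solution), hν (medium-pressure Hg lamp, Pyrex filter), acetone, −70 °C
Reagents that add atoms: none
Why: Acetone-sensitised triplet [2+2] photocycloaddition: the butenolide triplet adds ethylene stepwise through a 1,4-diradical and closes to the cyclobutane, joining one CH2 to the β-carbon (the future spiro carbon) and the other CH2 to the α-carbon (the future side-chain-bearing CH) in one operation. The closest known reaction type is the photocycloaddition of ethylene to 2(5H)-furanones and cyclic enones. The four-membered ring closes by an intermolecular two-bond [2+2] cycloaddition and is necessarily cis-fused to the lactone. Two stereocenters form: the quaternary β-carbon, set by the face of attack, and the α-carbon, which follows from the cis fusion. The step needs attack on the face that carries the angular methyl group, so that the lactone stays cis-fused to the cyclohexane: the cyclohexane chair (chain and oxiranyl group equatorial) folds under the opposite, concave face and shields it, whereas the convex face carries only the methyl group. Regioselectivity is no issue with symmetrical ethylene, and the oxirane mask leaves no second alkene for an intramolecular cycloaddition.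

Step 9
Reactants: 12 cyclobutane lactone
Product: 13 α-hydroxy lactone (OH on the ring-fusion carbon shared by cyclobutane and lactone)
Conditions: KN(SiMe3)2, THF, −78 °C; then 3-phenyl-2-(phenylsulfonyl)oxaziridine, −78 °C
Reagents that add atoms: 3-phenyl-2-(phenylsulfonyl)oxaziridine, O=S(=O)(N1OC1c1ccccc1)c1ccccc1
Why: Davis hydroxylation of the potassium lactone enolate at its only acidic position; the configuration of the new tertiary carbinol is dictated by the cis fusion of cyclobutane and lactone.

Step 10
Reactants: 13 α-hydroxy lactone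
Product: 14 lactol (masked 1-hydroxycyclobutane-1-carbaldehyde; either anomer)
Conditions: i-Bu2AlH (2.5 equiv), CH2Cl2, −78 °C; aqueous tartrate work-up
Reagents that add atoms: none
Why: Partial reduction of the γ-lactone stops at the lactol because the tetrahedral aluminate is stable at low temperature; no ring stereocenter is changed.

Step 11
Reactants: 14 lactol
Product: 17 bis(trimethylsilyl) ether of the spiro[4.5]decane keto diol, via spiro[3.5]nonane hydroxy aldehyde 15 (not isolated), via keto diol 16 (not isolated)
Conditions: KN(SiMe3)2 (2.1 equiv), THF, −78 to 0 °C; then Me3SiCl, −78 °C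
Reagents that add atoms: chlorotrimethylsilane, C[Si](C)(C)Cl
Why: Base-induced α-ketol rearrangement driven by relief of cyclobutane strain: the alkoxide of the open hydroxy aldehyde should shift the more substituted ring bond (to the quaternary carbon, with retention) onto the formyl carbon through the dipole-opposed O–C–C=O conformer, which sets the new carbinol centre cis to the tertiary oxygen; silylation of both alkoxides in the same flask prevents later ketol equilibration and hemiketal formation.

Step 12
Reactants: 17 bis-silyl keto diol; 18 tert-butyl 2-(diethoxyphosphoryl)acetate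
Product: 20 exocyclic (E)-enoate diol, via bis-silyl enoate 19 (not isolated)
Conditions: NaH, THF, 0 to 40 °C; then KF, MeOH, rt
Reagents that add atoms: none
Why: Horner–Wadsworth–Emmons olefination of the α-silyloxy cyclopentanone (ester expected anti to the silyloxy-bearing carbon; the tert-butyl ester resists lactonisation), followed by fluoride-catalysed methanolysis of the two trimethylsilyl ethers; no stereocenter is created.

Step 13
Reactants: 20 enoate diol
Product: 21 saturated tert-butyl ester diol (acetate arm trans to the secondary hydroxyl)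
Conditions: H2 (1 atm), [Ir(cod)(PCy3)(py)]PF6 (5 mol %), CH2Cl2, rt
Reagents that add atoms: none
Why: Hydroxyl-directed homogeneous hydrogenation, in which the cationic iridium catalyst bound to the allylic (and tertiary) hydroxyl delivers H2 to their face of the exocyclic alkene, so the new ring C–H is cis to the carbinol OH and the CH2CO2t-Bu arm trans to it.

Step 14
Reactants: 21 ester diol
Product: 22 secondary tert-butyldimethylsilyl ether with the tertiary alcohol free
Conditions: t-BuMe2SiOSO2CF3 (1.2 equiv), 2,6-lutidine, CH2Cl2, −78 °C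
Reagents that add atoms: tert-butyldimethylsilyl trifluoromethanesulfonate, CC(C)(C)[Si](C)(C)OS(=O)(=O)C(F)(F)F
Why: Silyl triflate silylation at low temperature is selective for the secondary over the tertiary alcohol and protects the secondary alcohol from the oxidant of step 16.

Step 15
Reactants: 22 silyl ether oxirane
Product: 23 aldehyde (ring-CH(CH3)CHO; both α-epimers)
Conditions: BF3·OEt2 (0.3 equiv), CH2Cl2, −78 °C
Reagents that add atoms: none
Why: Meinwald rearrangement, in which the Lewis acid opens the 2,2-disubstituted oxirane at its tertiary carbon and a 1,2-hydride shift gives the aldehyde from both epoxide epimers.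

Step 16
Reactants: 23 aldehyde
Product: 24 ring (Z)-enal (tetrasubstituted exocyclic alkene; CHO syn to the chain-bearing ring CH)
Conditions: IBX (2 equiv), DMSO, 70 °C
Reagents that add atoms: none
Why: IBX dehydrogenation of the aldehyde through its enol should place the new double bond toward the ring methine (the more substituted, more stable conjugated alkene), which erases the two uncontrolled centres.

Step 17
Reactants: 24 enal
Product: 25 enal dimethyl acetal
Conditions: HC(OMe)3, PPTS (cat.), MeOH, rt
Reagents that add atoms: trimethyl orthoformate, COC(OC)OC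
Why: Acid-catalysed acetalisation protects the enal against the base and hydride of steps 20 to 22, and its allyl-type oxocarbenium intermediate allows the alkene geometry to equilibrate.

Step 18
Reactants: 26 6-methylhept-5-en-2-one
Product: 27 6-methylhepta-1,5-dien-2-yl trifluoromethanesulfonate
Conditions: LiN(i-Pr)2, THF, −78 °C; then PhN(SO2CF3)2, −78 to 0 °C
Reagents that add atoms: N-phenylbis(trifluoromethanesulfonimide), O=S(=O)(N(c1ccccc1)S(=O)(=O)C(F)(F)F)C(F)(F)F
Why: Kinetic enolisation at the methyl group and O-sulfonylation of the enolate give the terminal enol triflate (enol triflate formation); no stereocenter is involved.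

Step 19
Reactants: 27 enol triflate; 28 acrolein
Product: 29 (2E)-8-methyl-4-methylidenenona-2,7-dienal
Conditions: Pd(OAc)2 (5 mol %), PPh3, Et3N, DMF, 60 °C
Reagents that add atoms: none
Why: Mizoroki–Heck vinylation of acrolein by the enol triflate, in which syn insertion and syn β-hydride elimination give the (E)-alkene.

Step 20
Reactants: 25 ester acetal; 29 dienal
Product: 30 β-hydroxy ester (aldol adduct; mixture at the two new centres)
Conditions: LiN(i-Pr)2 (2.2 equiv), THF, −78 °C; then 29, −78 °C
Reagents that add atoms: none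
Why: Aldol addition of the lithium ester enolate (the tertiary alcohol is carried as its alkoxide) to the aldehyde carbon of the dienal; the two new centres need no control because they are removed in step 21.

Step 21
Reactants: 30 aldol adduct
Product: 32 (E)-trienoate, via aldol acetate 31 (not isolated)
Conditions: Ac2O, Et3N, DMAP (cat.), CH2Cl2, 0 °C; then DBU, rt
Reagents that add atoms: none
Why: Acetylation of the secondary aldol hydroxyl and E1cB elimination should give the more stable (E)-alkene, with the dienyl chain trans to the ester and cis to the ring carbon.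

Step 22
Reactants: 32 trienoate
Product: 33 allylic alcohol (side-chain CH2OH in place)
Conditions: i-Bu2AlH (4 equiv), CH2Cl2, −78 to −20 °C
Reagents that add atoms: none
Why: 1,2-Reduction of the conjugated tert-butyl ester to the primary allylic alcohol with retention of all alkene geometries; the acetal and silyl ethers are inert.

Step 23
Reactants: 33 protected allylic alcohol
Product: 35 target CNP0246965.1, via tetraol acetal 34 (not isolated)
Conditions: n-Bu4NF, THF, rt to 40 °C; then AcOH–H2O, rt
Reagents that add atoms: water, O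
Why: Fluoride cleaves both silyl ethers and mild aqueous acid then hydrolyses the unsaturated dimethyl acetal to the enal (desilylation and acetal hydrolysis); no stereocenter is touched.

**Compound list**

1 | 3-iodopropan-1-ol | OCCCI | starting material
2 | (3-iodopropoxy)tri(propan-2-yl)silane | ICCCO[Si](C(C)C)(C(C)C)C(C)C | intermediate
3 | (S)-(+)-carvone | CC1=CC[C@@H](CC1=O)C(C)=C | starting material
4 | (5S,6R)-2-methyl-5-(prop-1-en-2-yl)-6-[3-(triisopropylsilyloxy)propyl]cyclohex-2-en-1-one | CC1=CC[C@H](C(C)=C)[C@@H](CCCO[Si](C(C)C)(C(C)C)C(C)C)C1=O | intermediate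
5 | 2,3-epoxy ketone of 4 (oxirane oxygen trans to isopropenyl) | C[C@]12O[C@H]1C[C@H](C(C)=C)[C@@H](CCCO[Si](C(C)C)(C(C)C)C(C)C)C2=O | intermediate
6 | chlorohydrin (3-chloro-2-hydroxy-2-methyl ketone; Cl trans to OH) | C[C@]1(O)[C@H](Cl)C[C@H](C(C)=C)[C@@H](CCCO[Si](C(C)C)(C(C)C)C(C)C)C1=O | intermediate
7 | (2S,5S,6R)-2-hydroxy-2-methyl-5-(prop-1-en-2-yl)-6-[3-(triisopropylsilyloxy)propyl]cyclohexan-1-one | C[C@]1(O)CC[C@H](C(C)=C)[C@@H](CCCO[Si](C(C)C)(C(C)C)C(C)C)C1=O | intermediate
8 | (triphenylphosphoranylidene)ketene | O=C=C=P(c1ccccc1)(c1ccccc1)c1ccccc1 | starting material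
9 | (4R,5S,7aS)-7a-methyl-5-(prop-1-en-2-yl)-4-[3-(triisopropylsilyloxy)propyl]-5,6,7,7a-tetrahydro-1-benzofuran-2(4H)-one | C[C@]12CC[C@H](C(C)=C)[C@@H](CCCO[Si](C(C)C)(C(C)C)C(C)C)C1=CC(=O)O2 | intermediate
10 | 5-(2-methyloxiran-2-yl) analogue of 9 (both oxirane epimers) | C[C@]12CC[C@H](C3(C)CO3)[C@@H](CCCO[Si](C(C)C)(C(C)C)C(C)C)C1=CC(=O)O2 | intermediate
11 | ethylene | C=C | starting material
12 | tricyclic cyclobutane lactone (new CH2 on the quaternary carbon cis to the angular methyl) | C[C@]12CC[C@H](C3(C)CO3)[C@@H](CCCO[Si](C(C)C)(C(C)C)C(C)C)[C@]14CC[C@@H]4C(=O)O2 | intermediate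
13 | α-hydroxy lactone of 12 | C[C@]12CC[C@H](C3(C)CO3)[C@@H](CCCO[Si](C(C)C)(C(C)C)C(C)C)[C@]14CC[C@]4(O)C(=O)O2 | intermediate
14 | lactol of 13 | C[C@]12CC[C@H](C3(C)CO3)[C@@H](CCCO[Si](C(C)C)(C(C)C)C(C)C)[C@]14CC[C@]4(O)C(O)O2 | intermediate
15 | spiro[3.5]nonane hydroxy aldehyde (open form of 14) | C[C@]1(O)CC[C@H](C3(C)CO3)[C@@H](CCCO[Si](C(C)C)(C(C)C)C(C)C)[C@]12CC[C@]2(O)C=O | intermediate
16 | spiro[4.5]decane keto diol (secondary OH cis to the tertiary C–O bond) | C[C@]1(O)CC[C@H](C3(C)CO3)[C@@H](CCCO[Si](C(C)C)(C(C)C)C(C)C)[C@]12CCC(=O)[C@@H]2O | intermediate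
17 | bis(trimethylsilyl) ether of 16 | C[C@]1(O[Si](C)(C)C)CC[C@H](C3(C)CO3)[C@@H](CCCO[Si](C(C)C)(C(C)C)C(C)C)[C@]12CCC(=O)[C@@H]2O[Si](C)(C)C | intermediate
18 | tert-butyl 2-(diethoxyphosphoryl)acetate | CCOP(=O)(CC(=O)OC(C)(C)C)OCC | starting material
19 | bis-silyl exocyclic (E)-enoate | C[C@]1(O[Si](C)(C)C)CC[C@H](C3(C)CO3)[C@@H](CCCO[Si](C(C)C)(C(C)C)C(C)C)[C@]12CC/C(=C\C(=O)OC(C)(C)C)[C@@H]2O[Si](C)(C)C | intermediate
20 | exocyclic (E)-enoate diol | C[C@]1(O)CC[C@H](C3(C)CO3)[C@@H](CCCO[Si](C(C)C)(C(C)C)C(C)C)[C@]12CC/C(=C\C(=O)OC(C)(C)C)[C@@H]2O | intermediate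
21 | saturated tert-butyl ester diol (arm trans to secondary OH) | C[C@]1(O)CC[C@H](C3(C)CO3)[C@@H](CCCO[Si](C(C)C)(C(C)C)C(C)C)[C@]12CC[C@@H](CC(=O)OC(C)(C)C)[C@@H]2O | intermediate
22 | secondary tert-butyldimethylsilyl ether of 21 | C[C@]1(O)CC[C@H](C3(C)CO3)[C@@H](CCCO[Si](C(C)C)(C(C)C)C(C)C)[C@]12CC[C@@H](CC(=O)OC(C)(C)C)[C@@H]2O[Si](C)(C)C(C)(C)C | intermediate
23 | aldehyde from Meinwald rearrangement (both α-epimers) | C[C@]1(O)CC[C@H](C(C)C=O)[C@@H](CCCO[Si](C(C)C)(C(C)C)C(C)C)[C@]12CC[C@@H](CC(=O)OC(C)(C)C)[C@@H]2O[Si](C)(C)C(C)(C)C | intermediate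
24 | ring (Z)-enal | C[C@]1(O)CC/C(=C(\C)C=O)[C@@H](CCCO[Si](C(C)C)(C(C)C)C(C)C)[C@]12CC[C@@H](CC(=O)OC(C)(C)C)[C@@H]2O[Si](C)(C)C(C)(C)C | intermediate
25 | dimethyl acetal of 24 | C[C@]1(O)CC/C(=C(\C)C(OC)OC)[C@@H](CCCO[Si](C(C)C)(C(C)C)C(C)C)[C@]12CC[C@@H](CC(=O)OC(C)(C)C)[C@@H]2O[Si](C)(C)C(C)(C)C | intermediate
26 | 6-methylhept-5-en-2-one | CC(=O)CCC=C(C)C | starting material
27 | 6-methylhepta-1,5-dien-2-yl trifluoromethanesulfonate | C=C(OS(=O)(=O)C(F)(F)F)CCC=C(C)C | intermediate
28 | acrolein (prop-2-enal) | C=CC=O | starting material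
29 | (2E)-8-methyl-4-methylidenenona-2,7-dienal | O=C/C=C/C(=C)CCC=C(C)C | intermediate
30 | aldol adduct (β-hydroxy ester; mixture at the two new centres) | C[C@]1(O)CC/C(=C(\C)C(OC)OC)[C@@H](CCCO[Si](C(C)C)(C(C)C)C(C)C)[C@]12CC[C@@H](C(C(=O)OC(C)(C)C)C(O)/C=C/C(=C)CCC=C(C)C)[C@@H]2O[Si](C)(C)C(C)(C)C | intermediate
31 | acetate of 30 | C[C@]1(O)CC/C(=C(\C)C(OC)OC)[C@@H](CCCO[Si](C(C)C)(C(C)C)C(C)C)[C@]12CC[C@@H](C(C(=O)OC(C)(C)C)C(OC(C)=O)/C=C/C(=C)CCC=C(C)C)[C@@H]2O[Si](C)(C)C(C)(C)C | intermediate
32 | (E)-trienoate | C[C@]1(O)CC/C(=C(\C)C(OC)OC)[C@@H](CCCO[Si](C(C)C)(C(C)C)C(C)C)[C@]12CC[C@@H](/C(C(=O)OC(C)(C)C)=C\C=C\C(=C)CCC=C(C)C)[C@@H]2O[Si](C)(C)C(C)(C)C | intermediate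
33 | protected side-chain allylic alcohol | C[C@]1(O)CC/C(=C(\C)C(OC)OC)[C@@H](CCCO[Si](C(C)C)(C(C)C)C(C)C)[C@]12CC[C@@H](/C(CO)=C\C=C\C(=C)CCC=C(C)C)[C@@H]2O[Si](C)(C)C(C)(C)C | intermediate
34 | tetraol dimethyl acetal | C[C@]1(O)CC/C(=C(\C)C(OC)OC)[C@@H](CCCO)[C@]12CC[C@@H](/C(CO)=C\C=C\C(=C)CCC=C(C)C)[C@@H]2O | intermediate
35 | CNP0246965.1 | C[C@]1(O)CC/C(=C(\C)C=O)[C@@H](CCCO)[C@]12CC[C@@H](/C(CO)=C\C=C\C(=C)CCC=C(C)C)[C@@H]2O | target

**Step count and risks**

Total step count: 23. Longest linear sequence: 21 steps (steps 1 to 17, then 20 to 23); steps 18 and 19 make the dienal fragment.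

The three steps most likely to fail:

Step 8. Ethylene may add with poor facial selectivity, or to the concave face, which gives the lactone trans-fused to the cyclohexane and the wrong configuration at the quaternary carbon; the triplet may also simply decay. The fallback builds the cyclobutane by ionic steps, sets out from 10 and comes back at 12. Copper-mediated conjugate addition of an allyl group (CH2=CHCH2MgBr, CuBr·SMe2, Me3SiCl, THF, −78 °C) should deliver the new C–C bond from the bulky cuprate to the convex face and give the allyl lactone F1. Ozonolysis with NaBH4 work-up gives the hydroxyethyl lactone F2, and mesylation (MeSO2Cl, Et3N) gives the mesylate F3. KN(SiMe3)2 then closes the four-membered ring by intramolecular alkylation of the lactone enolate to give 12.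

Step 11. The wrong ring bond (the CH2 instead of the quaternary carbon) may migrate, or the α-ketol may scramble at the carbinol carbon under base. The fallback needs no 1,2-shift because the carbinol carbon is bonded to the quaternary carbon from the start; it sets out from 10 and comes back at 16, which is silylated (Me3SiCl, imidazole) to 17. Conjugate addition of a vinyl cuprate (CH2=CHMgBr, CuBr·SMe2, Me3SiCl) gives the vinyl lactone F4. Enolate hydroxylation with KN(SiMe3)2 and the oxaziridine of step 9 is expected from the convex face and gives the hydroxy lactone F5. Mitsunobu inversion with benzoic acid (PPh3, DIAD) gives the benzoate F6. i-Bu2AlH cleaves the benzoate and reduces the lactone to the lactol F7, a masked 2-hydroxypent-4-enal. Intramolecular alkene hydroacylation with [Rh(dppe)]BF4 closes the cyclopentanone to 16.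

Step 16. The dehydrogenation may lose regiocontrol (hydrogen taken from the methyl group, giving the 2-substituted acrolein), may over-oxidise, or may leave the alkene geometry unequilibrated. The fallback goes through the allylic alcohol, sets out from 22 and comes back at 24. Aluminium amide-mediated isomerisation of the oxirane (diethylaluminium 2,2,6,6-tetramethylpiperidide, Et2AlN(C9H18), toluene, 0 °C) gives the 2-substituted allylic alcohol F8. MnO2 oxidises it to the α-methylene aldehyde F9. RhCl3·3H2O in ethanol at 80 °C then moves the double bond into the tetrasubstituted, ring-exocyclic conjugated position to give 24.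

**Further compounds**

F1 | step 8 | allyl lactone (allyl on the quaternary carbon cis to the angular methyl) | C[C@]12CC[C@H](C3(C)CO3)[C@@H](CCCO[Si](C(C)C)(C(C)C)C(C)C)[C@@]1(CC=C)CC(=O)O2
F2 | step 8 | hydroxyethyl lactone | C[C@]12CC[C@H](C3(C)CO3)[C@@H](CCCO[Si](C(C)C)(C(C)C)C(C)C)[C@@]1(CCO)CC(=O)O2
F3 | step 8 | mesylate of F2 | C[C@]12CC[C@H](C3(C)CO3)[C@@H](CCCO[Si](C(C)C)(C(C)C)C(C)C)[C@@]1(CCOS(C)(=O)=O)CC(=O)O2
F4 | step 11 | vinyl lactone (vinyl on the quaternary carbon cis to the angular methyl) | C[C@]12CC[C@H](C3(C)CO3)[C@@H](CCCO[Si](C(C)C)(C(C)C)C(C)C)[C@@]1(C=C)CC(=O)O2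
F5 | step 11 | α-hydroxy lactone (OH syn to vinyl) | C[C@]12CC[C@H](C3(C)CO3)[C@@H](CCCO[Si](C(C)C)(C(C)C)C(C)C)[C@@]1(C=C)[C@H](O)C(=O)O2
F6 | step 11 | inverted α-benzoyloxy lactone | C[C@]12CC[C@H](C3(C)CO3)[C@@H](CCCO[Si](C(C)C)(C(C)C)C(C)C)[C@@]1(C=C)[C@@H](OC(=O)c4ccccc4)C(=O)O2
F7 | step 11 | hydroxy lactol (masked 2-hydroxypent-4-enal) | C[C@]12CC[C@H](C3(C)CO3)[C@@H](CCCO[Si](C(C)C)(C(C)C)C(C)C)[C@@]1(C=C)[C@@H](O)C(O)O2
F8 | step 16 | 2-substituted allylic alcohol | C[C@]1(O)CC[C@H](C(=C)CO)[C@@H](CCCO[Si](C(C)C)(C(C)C)C(C)C)[C@]12CC[C@@H](CC(=O)OC(C)(C)C)[C@@H]2O[Si](C)(C)C(C)(C)C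
F9 | step 16 | α-methylene aldehyde | C[C@]1(O)CC[C@H](C(=C)C=O)[C@@H](CCCO[Si](C(C)C)(C(C)C)C(C)C)[C@]12CC[C@@H](CC(=O)OC(C)(C)C)[C@@H]2O[Si](C)(C)C(C)(C)C
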